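**Strategy.** Everything rests on cutting ring B at C29–C30 and C8–C32, so that the cyclobutane (ring D) arrives as a squarate-derived cyclobutenone. The key step exploits the fact that the adjacent quaternary carbons C30 (methyl) and C32 (oxygen) are shared by rings B and D, while C5 and C6 of ring B are both oxygenated: a tethered 2,3-bis(silyloxy)diene (C29=C5–C6=C8) adds across the cyclobutenone alkene C30=C32, closing rings A and B and setting C8, C29, C30 and C32 at once. The precursor is a 2-benzyloxy-3-methylcyclobutenone whose only ring stereocentre, C22, carries the diene chain; C24 is masked as a silyl ether and the two enol ethers are differentiated (O5 TMS, O6 TES).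

Key step: step 16

Remark on the chemistry: atom labels (C5, C6, …) are the positions of the heavy atoms in the target SMILES. C24 is carried from step 10 to step 22 as a mixture of its two carbinol epimers, which converge when C24 returns to the ketone. TBDPS = tert-butyldiphenylsilyl, TBS = tert-butyldimethylsilyl, TES = triethylsilyl, TMS = trimethylsilyl, Bn = benzyl, BOM = benzyloxymethyl, DMP = Dess–Martin periodinane.

## Side chain (steps 1–6)

Step 1
Reactants: 1 but-3-yn-1-ol
Product: 2 tert-butyl(but-3-yn-1-yloxy)diphenylsilane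
Conditions: t-BuPh2SiCl, imidazole, CH2Cl2, 0 °C to rt
Reagents that add atoms: tert-butyl(chloro)diphenylsilane, CC(C)(C)[Si](Cl)(c1ccccc1)c1ccccc1
Why: Silylation of a primary alcohol; the TBDPS ether is chosen because it must outlast the buffered HF of step 17.

Step 2
Reactants: 2 tert-butyl(but-3-yn-1-yloxy)diphenylsilane
Product: 3 5-(TBDPS-oxy)pent-2-yn-1-ol
Conditions: n-BuLi, THF, −78 °C; (CH2O)n, −78 °C to rt
Reagents that add atoms: formaldehyde (as paraformaldehyde), C=O
Why: Deprotonation of the terminal alkyne and 1,2-addition to formaldehyde (acetylide hydroxymethylation) adds C29.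

Step 3
Reactants: 3 5-(TBDPS-oxy)pent-2-yn-1-ol
Product: 4 (E)-5-(TBDPS-oxy)pent-2-en-1-ol
Conditions: NaAlH2(OCH2CH2OCH3)2, THF, 0 °C to rt; aq. KNaC4H4O6
Reagents that add atoms: none
Why: Alkoxide-directed trans-hydroalumination of a propargylic alcohol should give only the (E)-allylic alcohol.

Step 4
Reactants: 4 (E)-5-(TBDPS-oxy)pent-2-en-1-ol
Product: 5 (E)-(5-bromopent-3-en-1-yloxy)(tert-butyl)diphenylsilane
Conditions: CBr4, PPh3, CH2Cl2, 0 °C
Reagents that add atoms: tetrabromomethane, BrC(Br)(Br)Br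
Why: Appel reaction converts the primary allylic alcohol into the bromide without allylic transposition.

Step 5
Reactants: 6 isobutyronitrile; 5 (E)-(5-bromopent-3-en-1-yloxy)(tert-butyl)diphenylsilane
Product: 7 (E)-7-(TBDPS-oxy)-2,2-dimethylhept-4-enenitrile
Conditions: LiN(iPr)2, THF, −78 °C; then 5, −78 °C to rt
Reagents that add atoms: none
Why: SN2 alkylation of the lithiated nitrile by the primary allylic bromide builds the quaternary carbon C26 (nitrile alkylation).

Step 6
Reactants: 7 (E)-7-(TBDPS-oxy)-2,2-dimethylhept-4-enenitrile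
Product: 9 (E)-8-(TBDPS-oxy)-3,3-dimethyloct-5-en-2-one, via ketimine 8 (not isolated)
Conditions: MeLi, Et2O, 0 °C to rt; then 1 M aq. HCl, THF, 0 °C
Reagents that add atoms: methyllithium, [Li]C; water, O
Why: A nitrile takes up only one equivalent of MeLi (the metallo-imine is inert), and hydrolysis of the imine gives the methyl ketone whose methyl group is C23.

## Squarate partner (step 7)

Step 7
Reactants: 10 squaric acid
Product: 11 dibenzyl squarate (3,4-bis(benzyloxy)cyclobut-3-ene-1,2-dione)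
Conditions: BnOH, toluene, reflux, Dean–Stark trap
Reagents that add atoms: benzyl alcohol, OCc1ccccc1
Why: Azeotropic esterification of the vinylogous diacid, the standard preparation of dialkyl squarates.

## Cyclobutenone and diene (steps 8–15)

Step 8
Reactants: 9 (E)-8-(TBDPS-oxy)-3,3-dimethyloct-5-en-2-one; 11 dibenzyl squarate
Product: 14 (Z)-2,3-bis(benzyloxy)-4-[(5E)-8-(TBDPS-oxy)-3,3-dimethyl-2-oxooct-5-en-1-ylidene]cyclobut-2-en-1-one, via lithium aldolate 12 (not isolated), via tertiary acetate 13 (not isolated)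
Conditions: LiN(iPr)2, THF, −78 °C; 11, −78 °C; then Ac2O, DMAP, −78 to 0 °C; then DBU, 0 °C to rt
Reagents that add atoms: none
Why: Ketone 9 can be deprotonated only at C23 and adds 1,2 to a squarate carbonyl (aldol addition); acetylation of the aldolate and E1cB elimination should give the conjugated alkylidene as the (Z) isomer, which keeps the acyl group away from the neighbouring benzyloxy group.

Step 9
Reactants: 14 (Z)-alkylidene cyclobutenone
Product: 15 (4R)-2,3-bis(benzyloxy)-4-[(5E)-8-(TBDPS-oxy)-3,3-dimethyl-2-oxooct-5-en-1-yl]cyclobut-2-en-1-one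
Conditions: Cu(OAc)2·H2O (3 mol %), (R)-DTBM-SEGPHOS (3.3 mol %), (EtO)2MeSiH, t-BuOH, toluene, −20 to 0 °C
Reagents that add atoms: none
Why: Ligand-controlled copper hydride 1,4-reduction of a β,β-disubstituted enone puts hydride on C22 (attack at C23 would give an antiaromatic cyclobutadienolate) and the chiral bisphosphine selects the enantiotopic face, setting C22; the ligand antipode is used if the sense of induction proves opposite.

Step 10
Reactants: 15 (4R)-keto cyclobutenone
Product: 16 (4R)-2,3-bis(benzyloxy)-4-[(5E)-8-(TBDPS-oxy)-2-hydroxy-3,3-dimethyloct-5-en-1-yl]cyclobut-2-en-1-one (C24 epimers)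
Conditions: Zn(BH4)2, Et2O, 0 °C
Reagents that add atoms: none
Why: Borohydride reduces the saturated C24 ketone but not the vinylogous ester carbonyl of the ring, turning C24 into a temporary carbinol so that it cannot compete in steps 12, 15 and 16.

Step 11
Reactants: 16 C24 carbinol
Product: 17 (4R)-2,3-bis(benzyloxy)-4-[(5E)-2-(TBS-oxy)-8-(TBDPS-oxy)-3,3-dimethyloct-5-en-1-yl]cyclobut-2-en-1-one (C24 epimers)
Conditions: TBSOTf, 2,6-lutidine, CH2Cl2, −78 to 0 °C
Reagents that add atoms: tert-butyldimethylsilyl triflate, CC(C)(C)[Si](C)(C)OS(=O)(=O)C(F)(F)F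
Why: Silyl triflate silylation of a hindered secondary alcohol.

Step 12
Reactants: 17 C24 silyl ether
Product: 19 (4S)-2-(benzyloxy)-3-methyl-4-[(5E)-2-(TBS-oxy)-8-(TBDPS-oxy)-3,3-dimethyloct-5-en-1-yl]cyclobut-2-en-1-one (C24 epimers), via cyclobutenol adduct 18 (not isolated)
Conditions: MeLi, THF, −78 °C; then 2 M aq. HCl, 0 °C to rt
Reagents that add atoms: methyllithium, [Li]C
Why: 1,2-Addition of MeLi to the vinylogous ester carbonyl, then acid-induced allylic transposition with loss of benzyl alcohol (Stork–Danheiser sequence, standard for squarate adducts), gives the 2-alkoxy-3-methylcyclobutenone; C22 is untouched because its deprotonation would give an antiaromatic enolate.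

Step 13
Reactants: 19 cyclobutenone with (E)-alkene side chain
Product: 20 5,6-diol of 19 (mixture of diol diastereomers; C5 and C6 become carbonyls in step 14)
Conditions: OsO4 (2 mol %), N-methylmorpholine N-oxide, acetone/H2O, rt
Reagents that add atoms: N-methylmorpholine N-oxide, C[N+]1([O-])CCOCC1; water, O
Why: Catalytic osmylation is selective for the isolated disubstituted alkene over the tetrasubstituted, carbonyl-conjugated ring alkene.

Step 14
Reactants: 20 5,6-diol
Product: 21 (4S)-2-(benzyloxy)-3-methyl-4-[2-(TBS-oxy)-8-(TBDPS-oxy)-3,3-dimethyl-5,6-dioxooctyl]cyclobut-2-en-1-one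
Conditions: (COCl)2, DMSO, CH2Cl2, −78 °C; Et3N, −78 to −20 °C
Reagents that add atoms: none
Why: Swern oxidation converts a vicinal diol into the 1,2-diketone without C–C cleavage.

Step 15
Reactants: 21 1,2-diketone
Product: 23 (4S)-2-(benzyloxy)-3-methyl-4-[(4Z,6Z)-2-(TBS-oxy)-8-(TBDPS-oxy)-3,3-dimethyl-6-(triethylsilyloxy)-5-(trimethylsilyloxy)octa-4,6-dien-1-yl]cyclobut-2-en-1-one, via mono-TES enol ether 22 (not isolated)
Conditions: TESOTf (1.05 equiv), Et3N, CH2Cl2, −78 °C; then TMSOTf (1.2 equiv), −78 to 0 °C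
Reagents that add atoms: triethylsilyl triflate, CC[Si](CC)(CC)OS(=O)(=O)C(F)(F)F; trimethylsilyl triflate, C[Si](C)(C)OS(=O)(=O)C(F)(F)F
Why: Soft enolisation goes first toward the unhindered C8 (TES on O6) and then toward the neopentyl C29 (TMS on O5), each giving the (Z) enol ether, so both diene substituents point outward; the two silyl groups differ so that O5 can be unmasked before O6 in step 17.

## Key step

Step 16
Reactants: 23 cyclobutenone with tethered bis(silyloxy)diene
Product: 24 tricyclic cycloadduct (rings A, B and D): C20 cyclobutanone, C32 OBn, C30 CH3, C5=C6 enediol ether (O5 TMS, O6 TES), C8 CH2OTBDPS, C24 OTBS; C8, C22, C29, C30, C32 as in the target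
Conditions: Me2AlCl (1.2 equiv), CH2Cl2, −78 to −40 °C; aq. KNaC4H4O6
Reagents that add atoms: none
Why: Proposed new method: Me2AlCl, chelated between the C20 carbonyl and the benzyloxy oxygen, lowers the LUMO of the strained enone so that the electron-rich diene adds in a concerted but asynchronous [4+2] cycloaddition, the C29–C30 bond (enol ether terminus to enone β-carbon) forming ahead of the C8–C32 bond. The closest known reaction types are Diels–Alder reactions of cyclobutenones, including intramolecular ones, and intramolecular Diels–Alder reactions of 2,3-bis(silyloxy)dienes; a tetrasubstituted 2-alkoxy-3-alkylcyclobutenone has not served as dienophile. Ring B closes as the six-membered cycloadduct ring and ring A as the six-membered ring spanned by the tether C26–C24–C23–C22 between C29 and C30 (fused mode). C30 and C32 are controlled by C22, since the tether can bring the diene only to the cyclobutenone face that carries C23, and C29 and C8 are controlled by the endo transition state together with the (Z,Z) enol ether geometry, which places both new hydrogens cis to the C30 methyl and the C32 oxygen (cis A/B fusion). The step needs endo over exo selectivity, secured by Lewis-acid-enhanced secondary overlap with the C20 carbonyl and by the clash an exo diene would suffer with the in-plane methyl and benzyloxy groups, and it needs cycloaddition to outpace electrocyclic opening of the cyclobutenone to a vinylketene, secured by reaction at −78 to −40 °C with no free carbonyl at C24 to compete for the Lewis acid.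

## C5/C6 and C9 (steps 17–22)

Step 17
Reactants: 24 tricyclic cycloadduct
Product: 26 acyloin: C5 ketone, C6 hydroxyl (configured as in the target), via C6 triethylsilyloxy ketone 25 (not isolated)
Conditions: HF·pyridine, pyridine, THF, 0 °C
Reagents that add atoms: none
Why: Fluoride cleaves the TMS enol ether first; the resulting O5 enol ketonises by protonation of C6 on the exposed convex face (sets C6), and the C6 triethylsilyl ether is then removed while the hindered TBS and the TBDPS ethers survive.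

Step 18
Reactants: 26 acyloin
Product: 27 C5,C6-trans-diol (C5 and C6 as in the target)
Conditions: Me4NBH(OAc)3, MeCN/AcOH, −30 °C
Reagents that add atoms: none
Why: Hydroxyl-directed triacetoxyborohydride reduction delivers hydride from the C6 hydroxyl to the same face of the C5 ketone (sets C5, trans-diol), while the C20 ketone, which has no free neighbouring hydroxyl, is not reduced.

Step 19
Reactants: 27 trans-diol
Product: 28 C5 acetate, C6 hydroxyl
Conditions: Ac2O (1.1 equiv), pyridine, CH2Cl2, −20 °C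
Reagents that add atoms: acetic anhydride, CC(=O)OC(C)=O
Why: Selective acylation is expected at the C5 hydroxyl, which lies on the convex exterior flanked only by C–H bonds, whereas the C6 hydroxyl points into the concave pocket beside the C9 arm.

Step 20
Reactants: 28 C5 acetate
Product: 29 C5 acetate, C6 BOM ether
Conditions: BnOCH2Cl, iPr2NEt, Bu4NI (cat.), ClCH2CH2Cl, 50 °C
Reagents that add atoms: benzyl chloromethyl ether, ClCOCc1ccccc1
Why: Alkylation of the remaining hindered secondary alcohol with an activated chloromethyl ether under non-nucleophilic base; BOM is chosen so that it leaves together with the C32 benzyl ether in step 34.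

Step 21
Reactants: 29 fully protected tricycle
Product: 30 C9 primary alcohol and C24 secondary alcohol (C24 epimers)
Conditions: Bu4NF, AcOH, THF, rt
Reagents that add atoms: none
Why: Buffered fluoride removes the only two silyl ethers left (TBDPS on O9, TBS on O24) without touching the acetate or the benzyl-type ethers.

Step 22
Reactants: 30 diol
Product: 31 C9 aldehyde with C24 ketone (C5 OAc, C6 OBOM, C32 OBn, C20 cyclobutanone)
Conditions: DMP, pyridine, CH2Cl2, rt
Reagents that add atoms: none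
Why: Dess–Martin oxidation converts the primary alcohol into the aldehyde and both C24 epimers into the single C24 ketone under near-neutral conditions that do not epimerise C8.

## Bromoalkene fragment (steps 23–24)

Step 23
Reactants: 32 (E)-crotonaldehyde
Product: 34 (Z)-2-bromobut-2-enal, via dibromide 33 (not isolated)
Conditions: Br2, CH2Cl2, 0 °C; then Et3N, 0 °C to rt
Reagents that add atoms: bromine, BrBr
Why: Bromine addition followed by E1cB loss of HBr gives the 2-bromoenal with bromine cis to the methyl group (bromination–dehydrobromination).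

Step 24
Reactants: 34 (Z)-2-bromobut-2-enal
Product: 35 (Z)-2-bromobut-2-en-1-ol
Conditions: NaBH4, CeCl3·7H2O, MeOH, 0 °C
Reagents that add atoms: none
Why: Luche reduction gives clean 1,2-reduction of the enal with retention of alkene geometry.

## Ring C and end game (steps 25–34)

Step 25
Reactants: 31 C9 aldehyde; 35 (Z)-2-bromobut-2-en-1-ol
Product: 37 (9S)-allylic alcohol: C9 carbinol bearing the (Z)-1-hydroxybut-2-en-2-yl group (C15 CH2OH, C11=C13, methyl cis to C9), via alkenylchromium dichloride 36 (not isolated)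
Conditions: CrCl2 (6 equiv), NiCl2 (2 mol %), DMF, rt
Reagents that add atoms: none
Why: Nozaki–Hiyama–Kishi reaction: the alkenyl reagent of trivalent chromium adds to the aldehyde only (the C20 and C24 ketones and the acetate are tolerated) with retention of alkene geometry, and Felkin–Anh addition anti to the quaternary C32 is expected to set C9 as (S).

Step 26
Reactants: 37 (9S)-allylic alcohol
Product: 38 cyclopropane diol: C11 spiro carbon with C12 H2 and C13 H(CH3), methyl cis to C9, C11 and C13 as in the target; C9 and C15 hydroxyls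
Conditions: Et2Zn, CH2I2, CH2Cl2, 0 °C
Reagents that add atoms: diiodomethane, ICI
Why: Hydroxyl-directed Simmons–Smith cyclopropanation: A(1,3) strain with the cis methyl holds the C9–H in the alkene plane, so the zinc alkoxide of the (9S) carbinol delivers CH2 to one face only (the face away from C8), setting C11 and C13, and the stereospecific addition keeps the methyl cis to C9.

Step 27
Reactants: 38 cyclopropane diol
Product: 39 C15 aldehyde with free (9S) hydroxyl
Conditions: TEMPO (10 mol %), PhI(OAc)2, CH2Cl2, rt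
Reagents that add atoms: none
Why: Oxoammonium-catalysed oxidation is selective for the primary alcohol over the hindered secondary one.

Step 28
Reactants: 39 hydroxy aldehyde
Product: 40 C15 aldehyde with C9 triethylsilyl ether
Conditions: TESOTf, 2,6-lutidine, CH2Cl2, −78 °C
Reagents that add atoms: triethylsilyl triflate, CC[Si](CC)(CC)OS(=O)(=O)C(F)(F)F
Why: Silylation of the only free hydroxyl keeps C9 at the alcohol level during ring closure, so that neither a doubly activated cyclopropane nor a second directable ketone is present in steps 29 and 30.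

Step 29
Reactants: 40 aldehyde
Product: 41 ring C closed: C15 ketone, C20 tertiary hydroxyl (C20 as in the target)
Conditions: 2-(pentafluorophenyl)-6,7-dihydro-5H-pyrrolo[2,1-c][1,2,4]triazol-2-ium tetrafluoroborate (20 mol %), Et3N (20 mol %), THF, rt
Reagents that add atoms: none
Why: Carbene-catalysed intramolecular crossed benzoin reaction: the acyl anion equivalent formed at C15 adds to the strained C20 carbonyl, and because C15 is tethered through C11–C9–C8 it can reach only the upper face, so the C20 hydroxyl ends cis to the C32 oxygen (sets C20).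

Step 30
Reactants: 41 α-hydroxy ketone
Product: 42 C15 carbinol trans to the C20 hydroxyl (C15 as in the target)
Conditions: Me4NBH(OAc)3, MeCN/AcOH, −30 to 0 °C
Reagents that add atoms: none
Why: Hydroxyl-directed triacetoxyborohydride reduction delivers hydride from the C20 hydroxyl to the same face of C15 (sets C15), leaving the C24 ketone untouched and removing the rearrangement-prone α-ketol at once.

Step 31
Reactants: 42 C15,C20-diol
Product: 43 C5,C15-diacetate with C9 OTES, C6 OBOM, C32 OBn
Conditions: Ac2O, DMAP, Et3N, CH2Cl2, rt to 40 °C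
Reagents that add atoms: acetic anhydride, CC(=O)OC(C)=O
Why: DMAP-catalysed acylation takes the secondary C15 hydroxyl while the tertiary C20 hydroxyl is expected to remain free.

Step 32
Reactants: 43 diacetate
Product: 44 C9 secondary alcohol
Conditions: HF·pyridine, THF, 0 °C to rt
Reagents that add atoms: none
Why: Fluoride-mediated cleavage of the single silyl ether under conditions that leave acetates untouched.

Step 33
Reactants: 44 C9 alcohol
Product: 45 C9 ketone (target with O6 BOM and O32 Bn)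
Conditions: DMP, pyridine, CH2Cl2, rt
Reagents that add atoms: none
Why: Dess–Martin oxidation of the only secondary alcohol gives the cyclopropyl ketone without base, so the β-oxygenated C8 centre is not epimerised.

Step 34
Reactants: 45 protected target
Product: 46 CNP0157858.3
Conditions: H2 (1 atm), Pd(OH)2/C, EtOAc, rt
Reagents that add atoms: none
Why: Hydrogenolysis removes the benzyl ether on O32 and the BOM ether on O6 in one neutral operation; acetates, ketones and the cyclopropyl ketone are expected to survive under one atmosphere at room temperature.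

## Compound list

1 | but-3-yn-1-ol | C#CCCO | starting material
2 | tert-butyl(but-3-yn-1-yloxy)diphenylsilane | C#CCCO[Si](c1ccccc1)(c1ccccc1)C(C)(C)C | intermediate
3 | 5-(TBDPS-oxy)pent-2-yn-1-ol | OCC#CCCO[Si](c1ccccc1)(c1ccccc1)C(C)(C)C | intermediate
4 | (E)-5-(TBDPS-oxy)pent-2-en-1-ol | OC/C=C/CCO[Si](c1ccccc1)(c1ccccc1)C(C)(C)C | intermediate
5 | (E)-(5-bromopent-3-en-1-yloxy)(tert-butyl)diphenylsilane | BrC/C=C/CCO[Si](c1ccccc1)(c1ccccc1)C(C)(C)C | intermediate
6 | isobutyronitrile | CC(C)C#N | starting material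
7 | (E)-7-(TBDPS-oxy)-2,2-dimethylhept-4-enenitrile | N#CC(C)(C)C/C=C/CCO[Si](c1ccccc1)(c1ccccc1)C(C)(C)C | intermediate
8 | ketimine of 9 | CC(=N)C(C)(C)C/C=C/CCO[Si](c1ccccc1)(c1ccccc1)C(C)(C)C | intermediate (not isolated)
9 | (E)-8-(TBDPS-oxy)-3,3-dimethyloct-5-en-2-one | CC(=O)C(C)(C)C/C=C/CCO[Si](c1ccccc1)(c1ccccc1)C(C)(C)C | intermediate
10 | squaric acid | O=C1C(O)=C(O)C1=O | starting material
11 | dibenzyl squarate | O=C1C(OCc2ccccc2)=C(OCc2ccccc2)C1=O | intermediate
12 | lithium aldolate (racemic 4-oxido adduct of 9 and 11) | O=C1C(OCc2ccccc2)=C(OCc2ccccc2)C1(O[Li])CC(=O)C(C)(C)C/C=C/CCO[Si](c1ccccc1)(c1ccccc1)C(C)(C)C | intermediate (not isolated)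
13 | tertiary acetate of the aldol adduct (racemic) | O=C1C(OCc2ccccc2)=C(OCc2ccccc2)C1(OC(C)=O)CC(=O)C(C)(C)C/C=C/CCO[Si](c1ccccc1)(c1ccccc1)C(C)(C)C | intermediate (not isolated)
14 | (Z)-2,3-bis(benzyloxy)-4-[(5E)-8-(TBDPS-oxy)-3,3-dimethyl-2-oxooct-5-en-1-ylidene]cyclobut-2-en-1-one | O=C1C(OCc2ccccc2)=C(OCc2ccccc2)/C1=C/C(=O)C(C)(C)C/C=C/CCO[Si](c1ccccc1)(c1ccccc1)C(C)(C)C | intermediate
15 | (4R)-2,3-bis(benzyloxy)-4-[(5E)-8-(TBDPS-oxy)-3,3-dimethyl-2-oxooct-5-en-1-yl]cyclobut-2-en-1-one | O=C1C(OCc2ccccc2)=C(OCc2ccccc2)[C@H]1CC(=O)C(C)(C)C/C=C/CCO[Si](c1ccccc1)(c1ccccc1)C(C)(C)C | intermediate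
16 | C24 carbinol of 15 (C24 epimers) | O=C1C(OCc2ccccc2)=C(OCc2ccccc2)[C@H]1CC(O)C(C)(C)C/C=C/CCO[Si](c1ccccc1)(c1ccccc1)C(C)(C)C | intermediate
17 | C24 TBS ether of 16 (C24 epimers) | O=C1C(OCc2ccccc2)=C(OCc2ccccc2)[C@H]1CC(O[Si](C)(C)C(C)(C)C)C(C)(C)C/C=C/CCO[Si](c1ccccc1)(c1ccccc1)C(C)(C)C | intermediate
18 | 1-methylcyclobutenol adduct of 17 | CC1(O)C(OCc2ccccc2)=C(OCc2ccccc2)[C@H]1CC(O[Si](C)(C)C(C)(C)C)C(C)(C)C/C=C/CCO[Si](c1ccccc1)(c1ccccc1)C(C)(C)C | intermediate (not isolated)
19 | (4S)-2-(benzyloxy)-3-methyl-4-[(5E)-2-(TBS-oxy)-8-(TBDPS-oxy)-3,3-dimethyloct-5-en-1-yl]cyclobut-2-en-1-one (C24 epimers) | O=C1C(OCc2ccccc2)=C(C)[C@@H]1CC(O[Si](C)(C)C(C)(C)C)C(C)(C)C/C=C/CCO[Si](c1ccccc1)(c1ccccc1)C(C)(C)C | intermediate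
20 | 5,6-diol of 19 (diastereomer mixture) | O=C1C(OCc2ccccc2)=C(C)[C@@H]1CC(O[Si](C)(C)C(C)(C)C)C(C)(C)CC(O)C(O)CCO[Si](c1ccccc1)(c1ccccc1)C(C)(C)C | intermediate
21 | 5,6-diketone (C24 epimers) | O=C1C(OCc2ccccc2)=C(C)[C@@H]1CC(O[Si](C)(C)C(C)(C)C)C(C)(C)CC(=O)C(=O)CCO[Si](c1ccccc1)(c1ccccc1)C(C)(C)C | intermediate
22 | (6Z)-6-(triethylsilyloxy) enone (mono-TES enol ether of 21) | O=C1C(OCc2ccccc2)=C(C)[C@@H]1CC(O[Si](C)(C)C(C)(C)C)C(C)(C)CC(=O)/C(O[Si](CC)(CC)CC)=C/CO[Si](c1ccccc1)(c1ccccc1)C(C)(C)C | intermediate (not isolated)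
23 | Diels–Alder precursor: (4S)-2-(benzyloxy)-3-methylcyclobutenone with (4Z,6Z)-5-(TMS-oxy)-6-(TES-oxy)diene chain (C24 epimers) | O=C1C(OCc2ccccc2)=C(C)[C@@H]1CC(O[Si](C)(C)C(C)(C)C)C(C)(C)/C=C(O[Si](C)(C)C)/C(O[Si](CC)(CC)CC)=C/CO[Si](c1ccccc1)(c1ccccc1)C(C)(C)C | intermediate
24 | tricyclic cycloadduct, C5=C6 enediol ether (O5 TMS, O6 TES) | C[Si](C)(C)OC1=C(O[Si](CC)(CC)CC)[C@@H](CO[Si](c5ccccc5)(c5ccccc5)C(C)(C)C)[C@@]2(OCc5ccccc5)C(=O)[C@H]3CC(O[Si](C)(C)C(C)(C)C)C(C)(C)[C@@H]1[C@]32C | intermediate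
25 | C5 ketone with C6 triethylsilyloxy group | O=C1[C@@H](O[Si](CC)(CC)CC)[C@@H](CO[Si](c5ccccc5)(c5ccccc5)C(C)(C)C)[C@@]2(OCc5ccccc5)C(=O)[C@H]3CC(O[Si](C)(C)C(C)(C)C)C(C)(C)[C@@H]1[C@]32C | intermediate (not isolated)
26 | acyloin: C5 ketone, C6 hydroxyl | O=C1[C@@H](O)[C@@H](CO[Si](c5ccccc5)(c5ccccc5)C(C)(C)C)[C@@]2(OCc5ccccc5)C(=O)[C@H]3CC(O[Si](C)(C)C(C)(C)C)C(C)(C)[C@@H]1[C@]32C | intermediate
27 | C5,C6-trans-diol | O[C@@H]1[C@@H](O)[C@@H](CO[Si](c5ccccc5)(c5ccccc5)C(C)(C)C)[C@@]2(OCc5ccccc5)C(=O)[C@H]3CC(O[Si](C)(C)C(C)(C)C)C(C)(C)[C@@H]1[C@]32C | intermediate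
28 | C5 acetate, C6 hydroxyl | CC(=O)O[C@@H]1[C@@H](O)[C@@H](CO[Si](c5ccccc5)(c5ccccc5)C(C)(C)C)[C@@]2(OCc5ccccc5)C(=O)[C@H]3CC(O[Si](C)(C)C(C)(C)C)C(C)(C)[C@@H]1[C@]32C | intermediate
29 | C5 acetate, C6 BOM ether | CC(=O)O[C@@H]1[C@@H](OCOCc5ccccc5)[C@@H](CO[Si](c5ccccc5)(c5ccccc5)C(C)(C)C)[C@@]2(OCc5ccccc5)C(=O)[C@H]3CC(O[Si](C)(C)C(C)(C)C)C(C)(C)[C@@H]1[C@]32C | intermediate
30 | C9,C24-diol (C24 epimers) | CC(=O)O[C@@H]1[C@@H](OCOCc5ccccc5)[C@@H](CO)[C@@]2(OCc5ccccc5)C(=O)[C@H]3CC(O)C(C)(C)[C@@H]1[C@]32C | intermediate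
31 | C9 aldehyde, C24 ketone | CC(=O)O[C@@H]1[C@@H](OCOCc5ccccc5)[C@@H](C=O)[C@@]2(OCc5ccccc5)C(=O)[C@H]3CC(=O)C(C)(C)[C@@H]1[C@]32C | intermediate
32 | (E)-crotonaldehyde | C/C=C/C=O | starting material
33 | 2,3-dibromobutanal | CC(Br)C(Br)C=O | intermediate (not isolated)
34 | (Z)-2-bromobut-2-enal | C/C=C(\Br)C=O | intermediate
35 | (Z)-2-bromobut-2-en-1-ol | C/C=C(\Br)CO | intermediate
36 | (Z)-(1-hydroxybut-2-en-2-yl)chromium dichloride (trivalent chromium) | C/C=C(\[Cr](Cl)Cl)CO | intermediate (not isolated)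
37 | (9S)-allylic alcohol with (Z)-ethylidene at C11 | CC(=O)O[C@@H]1[C@@H](OCOCc5ccccc5)[C@@H]([C@H](O)/C(CO)=C\C)[C@@]2(OCc5ccccc5)C(=O)[C@H]3CC(=O)C(C)(C)[C@@H]1[C@]32C | intermediate
38 | cyclopropane diol (C9 and C15 hydroxyls) | CC(=O)O[C@@H]1[C@@H](OCOCc5ccccc5)[C@@H]([C@H](O)[C@]7(C[C@H]7C)CO)[C@@]2(OCc5ccccc5)C(=O)[C@H]3CC(=O)C(C)(C)[C@@H]1[C@]32C | intermediate
39 | C15 aldehyde, C9 hydroxyl | CC(=O)O[C@@H]1[C@@H](OCOCc5ccccc5)[C@@H]([C@H](O)[C@]7(C[C@H]7C)C=O)[C@@]2(OCc5ccccc5)C(=O)[C@H]3CC(=O)C(C)(C)[C@@H]1[C@]32C | intermediate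
40 | C15 aldehyde, C9 triethylsilyl ether | CC(=O)O[C@@H]1[C@@H](OCOCc5ccccc5)[C@@H]([C@H](O[Si](CC)(CC)CC)[C@]7(C[C@H]7C)C=O)[C@@]2(OCc5ccccc5)C(=O)[C@H]3CC(=O)C(C)(C)[C@@H]1[C@]32C | intermediate
41 | pentacycle: C15 ketone, C20 hydroxyl, C9 OTES | CC(=O)O[C@@H]1[C@@H](OCOCc5ccccc5)[C@H]2[C@H](O[Si](CC)(CC)CC)[C@]3(C[C@H]3C)C(=O)[C@@]3(O)[C@H]4CC(=O)C(C)(C)[C@@H]1[C@@]4(C)[C@@]23OCc5ccccc5 | intermediate
42 | C15 carbinol, C20 hydroxyl, C9 OTES | CC(=O)O[C@@H]1[C@@H](OCOCc5ccccc5)[C@H]2[C@H](O[Si](CC)(CC)CC)[C@]3(C[C@H]3C)[C@@H](O)[C@@]3(O)[C@H]4CC(=O)C(C)(C)[C@@H]1[C@@]4(C)[C@@]23OCc5ccccc5 | intermediate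
43 | C5,C15-diacetate, C9 OTES | CC(=O)O[C@@H]1[C@@H](OCOCc5ccccc5)[C@H]2[C@H](O[Si](CC)(CC)CC)[C@]3(C[C@H]3C)[C@@H](OC(C)=O)[C@@]3(O)[C@H]4CC(=O)C(C)(C)[C@@H]1[C@@]4(C)[C@@]23OCc5ccccc5 | intermediate
44 | C5,C15-diacetate, C9 hydroxyl | CC(=O)O[C@@H]1[C@@H](OCOCc5ccccc5)[C@H]2[C@H](O)[C@]3(C[C@H]3C)[C@@H](OC(C)=O)[C@@]3(O)[C@H]4CC(=O)C(C)(C)[C@@H]1[C@@]4(C)[C@@]23OCc5ccccc5 | intermediate
45 | C9 ketone; target carrying O6 BOM and O32 Bn | CC(=O)O[C@@H]1[C@@H](OCOCc5ccccc5)[C@H]2C(=O)[C@]3(C[C@H]3C)[C@@H](OC(C)=O)[C@@]3(O)[C@H]4CC(=O)C(C)(C)[C@@H]1[C@@]4(C)[C@@]23OCc5ccccc5 | intermediate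
46 | CNP0157858.3 | CC(=O)O[C@@H]1[C@@H](O)[C@H]2C(=O)[C@]3(C[C@H]3C)[C@@H](OC(C)=O)[C@@]3(O)[C@H]4CC(=O)C(C)(C)[C@@H]1[C@@]4(C)[C@@]23O | target

## Step count and risks

Total: 34 steps. Longest linear sequence: 31 steps (steps 1–6, 8–22 and 25–34).

**Step 16 (Proposed new method).** The Lewis acid may strip the silyl enol ethers, or the tetrasubstituted dienophile may react too slowly, so that the diene is lost before the cycloaddition occurs. The fallback is an anionic intramolecular double Michael reaction, which is known chemistry. It sets out from diketone 21, which is converted only into the mono-TES enol ether 22 (TESOTf, Et3N, −78 °C) and isolated. LiN(SiMe3)2 in THF at −78 °C removes a C29 proton to give the cross-conjugated lithium dienolate F1. F1 should add through C29 to C30 and then, through the resulting C32 enolate, to C8 of the silyloxy enone, giving the tricyclic lithium enolate F2. An acetic acid quench protonates C6 and the sequence comes back to the route at 25, which is desilylated to 26 as in step 17; the C8 configuration would have to be confirmed.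

**Step 9.** Enantioface discrimination may be poor because the two ring substituents on C22 are similar in size, or the ring carbonyl may be reduced in competition. The fallback sets out from 14: reduction without a chiral ligand ([(Ph3P)CuH]6 cat., (EtO)2MeSiH, t-BuOH) gives the racemic ketone F3, and the enantiomers are separated by preparative chromatography on a chiral stationary phase. The (4R) enantiomer comes back to the route at 15.

**Step 29.** The acyl anion equivalent may fail to add to the hindered C20 carbonyl, or the 1-acylcyclobutanol product may ring-expand by α-ketol rearrangement under the basic conditions. The fallback sets out from 40: SmI2 in THF at −78 °C, where the aldehyde is reduced first, should effect a reductive aldehyde–ketone (pinacol-type) cyclisation to the C15,C20-diol F4, whose C15 configuration is immaterial. DMP oxidation of the secondary C15 carbinol comes back to the route at 41.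

Further compounds
F1 | step 16 | lithium dienolate of 22 (O5 lithium, C29=C5) | O=C1C(OCc2ccccc2)=C(C)[C@@H]1CC(O[Si](C)(C)C(C)(C)C)C(C)(C)/C=C(O[Li])/C(O[Si](CC)(CC)CC)=C/CO[Si](c1ccccc1)(c1ccccc1)C(C)(C)C
F2 | step 16 | tricyclic lithium enolate (O5 lithium, C5=C6, O6 TES) | [Li]OC1=C(O[Si](CC)(CC)CC)[C@@H](CO[Si](c5ccccc5)(c5ccccc5)C(C)(C)C)[C@@]2(OCc5ccccc5)C(=O)[C@H]3CC(O[Si](C)(C)C(C)(C)C)C(C)(C)[C@@H]1[C@]32C
F3 | step 9 | racemic 2,3-bis(benzyloxy)-4-[(5E)-8-(TBDPS-oxy)-3,3-dimethyl-2-oxooct-5-en-1-yl]cyclobut-2-en-1-one | O=C1C(OCc2ccccc2)=C(OCc2ccccc2)C1CC(=O)C(C)(C)C/C=C/CCO[Si](c1ccccc1)(c1ccccc1)C(C)(C)C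
F4 | step 29 | C15,C20-diol with C9 OTES (C15 epimers) | CC(=O)O[C@@H]1[C@@H](OCOCc5ccccc5)[C@H]2[C@H](O[Si](CC)(CC)CC)[C@]3(C[C@H]3C)C(O)[C@@]3(O)[C@H]4CC(=O)C(C)(C)[C@@H]1[C@@]4(C)[C@@]23OCc5ccccc5
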